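The readings stem from a simulated flask from invented constants; scatter was added.

The constant I carry here is read from the runs: the forward rate at which a unit of monomer in chains becomes isomer of the product.

| flask | free monomer | initiator | temperature | remark | time |
|---|---|---|---|---|---|
| Friday's | 0.050 M | 0.5 mol% | 14 °C | run made earlier |  |
| Monday's | 0.050 M | 0.75 mol% | 22 °C | run made earlier |  |
| Saturday's | 0.025 M | 1 mol% | 14 °C | run made earlier |  |
| theta | 0.050 M | 1 mol% | 25 °C |  | 3.0 min |
| gamma | 0.050 M | 1 mol% |  | at 25 °C until 2.0 min, from then on at 10 °C | 3.0 min |
| delta | 0.050 M | 1 mol% | 10 °C |  | 3.0 min |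

| run | time / min | monomer in chains / % | free monomer / % |
|---|---|---|---|
| Friday's | 0.333 | 23 | 68 |
| Friday's | 1.00 | 43 | 27 |
| Friday's | 1.50 | 33 | 10 |
| Friday's | 2.50 | 21 | 2 |
| Friday's | 4.00 | 13 | 0 |
| Monday's | 0.200 | 36 | 59 |
| Monday's | 0.667 | 38 | 13 |
| Monday's | 1.00 | 25 | 3 |
| Monday's | 1.50 | 20 | 4 |
| Monday's | 2.50 | 18 | 4 |
| Saturday's | 0.333 | 23 | 69 |
| Saturday's | 0.500 | 33 | 59 |
| Saturday's | 1.00 | 45 | 28 |
| Saturday's | 2.50 | 23 | 6 |
| Saturday's | 4.00 | 11 | 3 |

(readings scatter by 2 percentage points)

- the numbers in the tables scatter with a standard deviation of 2 percentage points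
- what may be going on: free monomer + initiator -> living end + monomer in chains; free monomer + living end -> monomer in chains + living end; monomer in chains <-> isomer of the product

1. which flask leads in amount of monomer in chains, in percent of the free monomer charged ("all alike" within 1.5 percentage points) (theta / gamma / delta / all alike)
2. how much monomer in chains is there at the end, in percent of the free monomer charged: theta
3. how much monomer in chains is there at the end, in percent of the free monomer charged: gamma
4. how much monomer in chains is there at the end, in percent of the free monomer charged: delta

Isomer is what free monomer and monomer in chains together lack, so its gain divided by the area under the chain curve gives that rate, neglecting any return. Early readings give 1.17 min⁻¹ on Friday and 2.41 min⁻¹ on Monday. Taking the logarithm as straight in temperature, I get 3.16 min⁻¹ at 25 °C and 0.815 min⁻¹ at 10 °C.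

Now I follow one molecule up the ladder. The first rung is entry into chains. Friday and Saturday have equal [initiator] and lose free monomer at 1.38 min⁻¹ and 1.35 min⁻¹, so I scale the loss with [initiator]. With Monday's 3.24 min⁻¹ for the temperature, delta gets 2.22 min⁻¹. Its free monomer half-life of 0.312 min is shorter than the 0.850 min of its chains, so delta's chains pile up and then drain.

The next rung is the drain, measured by the turn count, the forward rate times the time, or the number of chances to leave that a chain unit present from the start has had. It is 9.49 for theta, 7.14 for gamma and 2.45 for delta.

The top rung is balance. Pooling the late chain readings, and ignoring any temperature shift, gives a reading of 15.5 %. I put theta and gamma there, under thermodynamic control, and delta under kinetic control at 27.1 %.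

The forecast also picks delta, with 21.5 % for theta, 14 % for gamma and 24 % for delta. It holds that “the equilibrium chain share rises with temperature”, and its theta stands higher than my 15.5 %.

The flasks give 14.5 % for theta, 13.6 % for gamma and 21.6 % for delta, so delta leads.

    free monomer + initiator → living end + monomer in chains (k = 11.3 L mol⁻¹ s⁻¹, Ea = 42.0 kJ mol⁻¹)
    free monomer + living end → monomer in chains + living end, rate k2*[living end]*[free monomer] (k = 178 L mol⁻¹ s⁻¹, Ea = 41.0 kJ mol⁻¹)
    monomer in chains ⇌ isomer of the product (K = 5.90, k = 0.0606 s⁻¹, Ea = 68.0 kJ mol⁻¹, ΔH = −6.00 kJ mol⁻¹)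
    (constants at 25 °C)

Gamma left until 50 s, still at 25 °C, has a turn count of 2.64, close to delta's 2.45. That neighbour holds 22.3 % monomer in chains, against delta's 21.6 %, beside 76.3 % isomer of the product.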